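The target is what is asked, and it is read through the substrate: on Saturday's run at 2.50 min the two sum to 98.2%, so I take the end state as full conversion and ask how fast it is approached.

the same everywhere: gas phase 13 mM (held)

| run | substrate | free catalyst | remark | time |
|---|---|---|---|---|
| Saturday's | 0.050 M | 1 mM | run made earlier |  |
| Sunday's | 0.20 M | 1 mM | run made earlier |  |
| Tuesday's | 0.10 M | 0.50 mM | run made earlier |  |
| flask | 0.10 M | 1.0 mM |  | 2.5 min |

| run | time / min | target / % | substrate / % |
|---|---|---|---|
| Saturday's | 0.667 | 65.4 | 35.3 |
| Saturday's | 1.33 | 82.0 | 18.4 |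
| Saturday's | 2.00 | 87.5 | 11.6 |
| Saturday's | 2.50 | 90.5 | 7.7 |
| Saturday's | 3.00 | 92.1 | 5.6 |
| Sunday's | 0.250 | 35.8 | 64.6 |
| Sunday's | 0.833 | 68.7 | 30.5 |
| Sunday's | 1.33 | 79.5 | 20.1 |
| Sunday's | 2.00 | 86.8 | 13.2 |
| Sunday's | 3.00 | 91.1 | 8.8 |
| Tuesday's | 0.667 | 48.0 | 53.5 |
| Tuesday's | 1.33 | 66.6 | 31.5 |
| Tuesday's | 2.00 | 75.7 | 23.6 |
| Tuesday's | 2.50 | 82.1 | 19.3 |
| Tuesday's | 3.00 | 85.4 | 14.6 |

(standard deviation of a reading: 1 percentage point)

- at the start none of the gas is dissolved
- the analysis behind the earlier runs scatters by 1 percentage point, standard deviation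
- steps that have been proposed: gas phase <-> dissolved gas; substrate + dissolved gas + free catalyst -> free catalyst + target; 2 dissolved gas -> self-condensation product; 2 free catalyst -> spent catalyst; dissolved gas -> decomposed reagent

* target at 2.5 min, in percent of the substrate charged
* concentration of dissolved gas in solution at 2.5 min, in percent of saturation

From below, Sunday's run holds 86.8% target at 2.00 min. From above, Saturday's run holds 92.1% at 3.00 min. The flask has their catalyst, a substrate charge between theirs and a time between those readings, so I expect it inside that bracket.

To tighten it, define the exposure E as ln(100/substrate %), the pseudo-first-order count of e-foldings. Averaged over those two runs, E reads 2.09 at 2.00 min and 2.66 at 3.00 min. If free catalyst is lost in pairs to spent catalyst, it falls late on inversely with time, and if dissolved gas also stays steady, E then gains a fixed amount per doubling of time. Call this the doubling gain G, here 0.969. For 2.5 min my reckoning gives E = 2.40, so 90.9% target, from readings that scatter by 1 percentage point.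

The forecast says 90% (88% to 92%), inside the bracket, and 90% of saturation (70% to 99%), reasoning that “Dissolved gas should be near saturation”.

The flask gives 90.4% target and 97.7% of saturation, 7.7 points above the forecast; its 9.6% of substrate left means E = 2.34, against my 2.40. gas phase ⇌ dissolved gas, rate k1*(csat - [dissolved gas]) (kL = 2.30 s⁻¹); substrate + dissolved gas + free catalyst → free catalyst + target (k = 3500 M⁻² s⁻¹); 2 dissolved gas → self-condensation product (k = 0.380 M⁻¹ s⁻¹); 2 free catalyst → spent catalyst (k = 16.0 M⁻¹ s⁻¹); dissolved gas → decomposed reagent (k = 0.0390 s⁻¹)

In the flask at 2.5 min the target step uses dissolved gas at 0.15 of the rate of its decomposition, whose half-life, 0.30 min, is short against 2.5 min. Even so, dissolved gas is made 1.00 times as fast as it is used up, each step taken net, and stands at 0.0127 M. Read the same flask at 6.0 min, twice 3.00 min: one doubling gives E = 3.63, so 2.65% substrate and 97.3% target; computed, it holds 3.28% and 96.7%.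

(The data come from a simulation with constants of no real substance, and the scatter is random.)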